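The reading at 20 h was what I wanted from this flask, in which D and G form the links X; the readings stopped at 15.0 h.

| flask | D | G | Q | temperature | remark | time |
|---|---|---|---|---|---|---|
| Saturday's | 0.20 M | 0.20 M | 0.020 M | 20 °C | the very flask that is asked about, followed so far |  |
| Tuesday's | 0.20 M | 0.20 M | 0.020 M | 26 °C | run made earlier |  |
| flask | 0.20 M | 0.200 M | 0.0200 M | 20 °C |  | 20 h |

| run | time / h | X / % |
|---|---|---|
| Saturday's | 1.00 | 53.5 |
| Saturday's | 3.00 | 67.4 |
| Saturday's | 6.00 | 69.0 |
| Saturday's | 8.00 | 69.4 |
| Saturday's | 12.0 | 69.5 |
| Saturday's | 15.0 | 69.3 |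
| Tuesday's | 1.00 | 61.7 |
| Tuesday's | 3.00 | 68.0 |
| Tuesday's | 6.00 | 69.1 |
| Tuesday's | 8.00 | 68.2 |
| Tuesday's | 12.0 | 68.9 |
| Tuesday's | 15.0 | 68.6 |

(readings scatter by 0.5 percentage points)
- north-west: change nothing and wait 40 h more
- south-west: at 20 h take out 90% of the X then present, then wait 40 h
- north: at 20 h raise the temperature by 25 K, then wait 40 h
- west: at 20 h add G, 50.0% of the amount charged, then wait 40 h
- X that was removed still counts
- on the list of suspects stand: D + G -> X; G + Q -> J; G -> Z
- additions bring no volume worth counting
1. X, in percent of the D first charged, at 20 h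
2. which option adds most X ("none" when 2 percentage points or less is all one gets) (north-west / south-west / north / west / none)
3. X present, with what was taken out counted in, in percent of the D first charged, after south-west
4. X present, with what was taken out counted in, in percent of the D first charged, after west

First I asked which numbers had to be good. Time hardly mattered: in Saturday's run X lay flat from 6.00 h, with a mean reading of 69.3%, and I took that as my value at 20 h. Temperature hardly mattered either: Tuesday's mean was 68.7%, 0.6 percentage points away, against a scatter of 0.5 points. The suspects hold no back step, so I read flat X beside free D as c_G near nil, and I let J take the whole c_Q charged. The balance of G then gave c_Z = 0.0414 M, a small difference, so errors grow in it: a relative error in c_G returns 4.83 times larger, one in plateau X 3.35 times, one in c_Q 0.483 times.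

Dividing the rate of X by the rate of Z removes both time and c_G: dc_X/dc_Z = c_D/S. Integrated, S = c_Z / ln(c_D charged / c_D left) = 0.0351 M as a reading. S is the split concentration, the c_D at which G goes equally fast to X and to Z, a selectivity factor in concentration units.

For 20 h I reckoned c_D at 0.0614 M, so new G would go to X with share 63.7%, falling as D falls. Waiting, heating and removing X supply no G, so I kept 69.3% for south-west. West adds 0.100 M of G. If X took half of that, S would demand 0.0590 M for Z, more than the other half, so X gains slightly less and ends just under 94.3%.

The forecast gave 69.4%, west, 81% and 86%, saying “the data do not settle it”; it stood above my south-west and below my west.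

The flask gave 69.6%, west as best with 24 points gained, 69.6% and 93.4%.

    D + G → X (k = 0.140 L mol⁻¹ min⁻¹, Ea = 74.0 kJ mol⁻¹)
    G + Q → J (k = 2.00 L mol⁻¹ min⁻¹, Ea = 40.0 kJ mol⁻¹)
    G → Z (k = 0.00480 min⁻¹, Ea = 85.0 kJ mol⁻¹)
    (constants at 20 °C)

At 20.0 h the flask held G 0% and D 30.4% of charge. Put to use on west, S assigns 0.0540 M to Z for that fall of D, and with the gain in X this sums to 0.102 M against 0.100 M added.

In the neighbour flask charged with 0.0050 M of Q, the G that Q no longer takes, at share 63.7%, gives X 74.1%; computed, 74.2%.

Readings and results stem from a simulated flask on assumed constants; scatter was added.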